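**Plan**

1. Retrosynthesis: cut the C8–O acyl bond; trace the C7 acrylic acid (C11=C13, C12) back to an allyl group and the C6/C8 carbinols back to a ring B 6,8-dione; then cut C7–C11 (allylation), C7–C8 (Claisen, ring B), C1–C10 (acyl anion to enoate, ring A) and C4–C5 (enolate alkylation).
2. Enabling feature (eudesmane numbering): the C1 and C8 oxygens are 1,4-related across the quaternary C10 (O–C1–C10–C9–C8–O), the retron of an acyl anion adding to C10 of a β-methyl enoate; C4 and C5 lie α to carbonyl carbons (C15, C6) and can be equilibrated afterwards.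
3. Forward: a pyranone-derived dienolate is alkylated (C4–C5), ring A is closed by a carbene-catalysed Stetter reaction, ring B by Dieckmann condensation; then C7 allylation, dione-to-enone transposition, epoxidation and dissolving-metal reduction, O8 acylation, conversion of allyl into the acrylic acid, C15 oxidation, desilylation.
4. Stereochemistry: C10 from the chiral carbene; C4/C5 by base equilibration to the trans-decalin with equatorial C15; C1 by axial hydride attack; C6 and C7 by α-face epoxidation anti to the C10 methyl; C7–H and C8 by thermodynamic dissolving-metal reduction.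

Key step: step 4

Assumption: the target is taken in the open form drawn (free 6-OH, C15 aldehyde, C12 acid); closure of 6-OH onto C15 (peri lactol) or C12 (trans-fused lactone) is expected to be slow under the neutral to weakly acidic conditions of the last steps.

Locants: decalins carry eudesmane locants (ring A = C1–C5, C10; ring B = C5–C10; C15 on C4; C11–C13 on C7); β is the face of the C10 methyl. TES = triethylsilyl, TBS = tert-butyldimethylsilyl.

**Route**

Step 1
Reactants: 1 methyl hex-5-enoate
Product: 3 methyl 2-bromohex-5-enoate (racemic), via ketene silyl acetal 2 (not isolated)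
Conditions: LiN(i-Pr)2, THF, −78 °C; Me3SiCl; then N-bromosuccinimide, −78 to 0 °C
Reagents that add atoms: N-bromosuccinimide (O=C1CCC(=O)N1Br)
Why: Kinetic ester enolate formation, O-silylation and electrophilic α-bromination of the ketene silyl acetal should give the α-bromo ester without touching the terminal alkene; the new centre is racemic, which is immaterial because it is equilibrated later.

Step 2
Reactants: 4 4,6-dimethyl-2H-pyran-2-one; 3 methyl 2-bromohex-5-enoate
Product: 6 dimethyl (2E)-4-acetyl-5-(but-3-en-1-yl)-3-methylhex-2-enedioate (mixture of the four C4/C5 stereoisomers), via sodium dienolate 5 (not isolated)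
Conditions: NaOMe (1.0 equiv), MeOH, 0 °C to rt; evaporate; DMF, 3, NaI (cat.), rt
Reagents that add atoms: sodium methoxide ([Na+].[O-]C)
Why: Methoxide opens the pyranone at the lactone carbonyl to a delocalised dienolate that should react, like an extended ketone enolate, at the carbon next to the ketone (eudesmane C5) in an SN2 alkylation by the α-bromo ester (acetoacetate-type alkylation), forming C4–C5; the anion scrambles the alkene geometry so the hindered product should settle as the 2E isomer, and both new centres are left uncontrolled on purpose.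

Step 3
Reactants: 6 dimethyl (2E)-4-acetyl-5-(but-3-en-1-yl)-3-methylhex-2-enedioate
Product: 8 dimethyl (2E)-4-acetyl-3-methyl-5-(3-oxopropyl)hex-2-enedioate (same stereoisomer mixture), via ozonide 7 (not isolated)
Conditions: O3, CH2Cl2, −78 °C, Sudan Red 7B end-point; PPh3, −78 °C to rt
Reagents that add atoms: ozone ([O-][O+]=O)
Why: Ozonolysis with reductive work-up should cleave the electron-rich monosubstituted alkene well before the electron-poor trisubstituted enoate and free the C1 aldehyde, which is used without delay because C5–H is acidic.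

Step 4
Reactants: 8 dimethyl (2E)-4-acetyl-3-methyl-5-(3-oxopropyl)hex-2-enedioate
Product: 9 methyl (3R)-2-acetyl-3-(2-methoxy-2-oxoethyl)-3-methyl-4-oxocyclohexane-1-carboxylate (C1/C2 epimer mixture; drawn 1R,2S,3R)
Conditions: cis-2-(pentafluorophenyl)-5a,10b-dihydro-4H,6H-indeno[2,1-b][1,2,4]triazolo[4,3-d][1,4]oxazin-2-ium tetrafluoroborate (20 mol %; of the handedness that a test run shows to deliver the 10R product), KN(SiMe3)2 (20 mol %), toluene, 23 °C
Reagents that add atoms: none
Why: The triazolylidene adds to the C1 aldehyde and proton transfer gives the Breslow intermediate, an acyl anion equivalent that adds to C10 of the E-enoate; protonation of the ester enolate at C9 and loss of the carbene release the C1 ketone. The closest known reaction type is the triazolium-catalysed asymmetric intramolecular Stetter reaction of aldehydes tethered to β,β-disubstituted acceptors, which delivers quaternary centres. Ring A is closed in a 6-exo-trig mode through the new C1–C10 bond. The only new stereocentre, C10, is set by the chiral carbene, which should steer the acyl anion to the Si face of C10 of the E-enoate (10R). The step needs conjugate addition to win over benzoin-type addition to the C6 ketone and over aldol reactions of the acidic C5–H, and this is secured because those additions are reversible whereas the Stetter addition is not. The same C5–H acidity lets C5 epimerise under the basic conditions, so every C4/C5 isomer can pass through a matched transition state and the mixture should converge on one C10 configuration.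

Step 5
Reactants: 9 methyl (3R)-2-acetyl-3-(2-methoxy-2-oxoethyl)-3-methyl-4-oxocyclohexane-1-carboxylate
Product: 10 methyl 10β-methyl-1,6,8-trioxo-5α-decalin-4α-carboxylate (6,8-dione enolised)
Conditions: NaOMe (3 equiv), MeOH, rt to reflux; 1 M HCl to pH 3, 0 °C
Reagents that add atoms: none
Why: Dieckmann (intramolecular Claisen) condensation of the methyl ketone enolate (C7) onto the C8 ester closes ring B as the stabilised six-membered 1,3-dione enolate, the only irreversible outcome among the possible aldol and Claisen modes (attack on the C15 ester would give a strained cyclopentanedione), while methoxide epimerises C5 (α to acetyl) and C4 (α to the ester) before closure so that the trans-fused decalin with the equatorial 4α-ester is expected.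

Step 6
Reactants: 10 methyl 10β-methyl-1,6,8-trioxo-5α-decalin-4α-carboxylate
Product: 11 methyl 7-allyl-10β-methyl-1,6,8-trioxo-5α-decalin-4α-carboxylate (enol form)
Conditions: allyl methyl carbonate (1.05 equiv), Pd(PPh3)4 (3 mol %), THF, rt
Reagents that add atoms: allyl methyl carbonate (C=CCOC(=O)OC)
Why: Tsuji–Trost allylation under neutral conditions: the acidic dione is the soft nucleophile for the π-allylpalladium complex and any O-allyl enol ether re-ionises, so mono-C-allylation at C7 should dominate while the C1 ketone and the ester stay inert.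

Step 7
Reactants: 11 methyl 7-allyl-10β-methyl-1,6,8-trioxo-5α-decalin-4α-carboxylate
Product: 12 methyl 7-allyl-8-methoxy-10β-methyl-1,6-dioxo-5α-decal-7-ene-4α-carboxylate
Conditions: MeOH, p-toluenesulfonic acid monohydrate (cat.), reflux through 3 Å molecular sieves
Reagents that add atoms: methanol (CO)
Why: Acid-catalysed O-alkylation of the enolised 2-substituted 1,3-dione gives the vinylogous ester, expected at the less hindered C8 carbonyl because C6 is flanked by the ring fusion and the peri C4 ester; the regioisomer would converge on the same diol 18 through steps 8 to 11.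

Step 8
Reactants: 12 methyl 7-allyl-8-methoxy-10β-methyl-1,6-dioxo-5α-decal-7-ene-4α-carboxylate
Product: 14 7-allyl-1β-hydroxy-4α-(hydroxymethyl)-10β-methyl-5α-decal-6-en-8-one, via triol enol ether 13 (not isolated)
Conditions: LiAlH4 (excess), THF, 0 °C; then 1 M HCl, THF, 0 °C to rt
Reagents that add atoms: water (O)
Why: Stork–Danheiser transposition: LiAlH4 reduces the C6 vinylogous ester carbonyl, the C15 ester and the C1 ketone (axial attack from the α face, anti to the axial C10 methyl, gives the equatorial 1β-alcohol), and aqueous acid then hydrolyses the enol ether with loss of the C6 hydroxyl to give the 8-oxo-6-ene.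

Step 9
Reactants: 14 7-allyl-1β-hydroxy-4α-(hydroxymethyl)-10β-methyl-5α-decal-6-en-8-one
Product: 15 7-allyl-10β-methyl-1β-(TES-oxy)-4α-(TES-oxymethyl)-5α-decal-6-en-8-one
Conditions: Et3SiCl (2.5 equiv), imidazole, 4-(dimethylamino)pyridine (cat.), DMF, 0 °C to rt
Reagents that add atoms: chlorotriethylsilane (CC[Si](Cl)(CC)CC)
Why: Standard silylation; the small silyl chloride should reach both the primary C15 hydroxyl and the neopentyl C1 hydroxyl, and it removes the C15 hydroxyl as a possible oxa-Michael donor toward C6.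

Step 10
Reactants: 15 7-allyl-10β-methyl-1β-(TES-oxy)-4α-(TES-oxymethyl)-5α-decal-6-en-8-one
Product: 16 7β-allyl-6α,7α-epoxy-10β-methyl-1β-(TES-oxy)-4α-(TES-oxymethyl)-5α-decalin-8-one
Conditions: H2O2 (30 % aq.), NaOH, MeOH–THF, 0 °C
Reagents that add atoms: hydrogen peroxide (OO)
Why: Weitz–Scheffer nucleophilic epoxidation of the α-alkyl enone; hydroperoxide should add to C6 from the α face, away from the axial C10 methyl that is syn-axial to C6 and C8, which sets the C6–O bond α and leaves the allyl group β on C7.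

Step 11
Reactants: 16 7β-allyl-6α,7α-epoxy-10β-methyl-1β-(TES-oxy)-4α-(TES-oxymethyl)-5α-decalin-8-one
Product: 18 7β-allyl-10β-methyl-1β-(TES-oxy)-4α-(TES-oxymethyl)-5α-decalin-6α,8α-diol, via β-hydroxy ketone 17 (not isolated)
Conditions: Li (excess), NH3(l), THF, t-BuOH, −78 to −33 °C; NH4Cl
Reagents that add atoms: none
Why: Dissolving-metal reduction: two-electron cleavage of the Cα–O bond of the epoxy ketone gives the C7/C8 enolate with the 6α-alkoxide intact, protonation at C7 from the axial α direction places the allyl group equatorial (β), and the regenerated C8 ketone is reduced under thermodynamic control to the equatorial 8α-alcohol; isolated alkene and silyl ethers are inert.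

Step 12
Reactants: 19 methyl 2-(hydroxymethyl)acrylate
Product: 20 methyl 2-[(TBS-oxy)methyl]acrylate
Conditions: t-BuMe2SiCl, imidazole, CH2Cl2, 0 °C to rt
Reagents that add atoms: tert-butylchlorodimethylsilane (CC(C)(C)[Si](C)(C)Cl)
Why: Standard silylation of a primary allylic alcohol.

Step 13
Reactants: 20 methyl 2-[(TBS-oxy)methyl]acrylate
Product: 21 2-[(TBS-oxy)methyl]acrylic acid
Conditions: LiOH, THF–H2O, 0 °C; 1 M HCl to pH 3–4, 0 °C
Reagents that add atoms: lithium hydroxide ([Li+].[OH-])
Why: Saponification of the methyl ester at low temperature; the silyl ether is base-stable and the α-substituted acrylate resists conjugate addition of hydroxide.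

Step 14
Reactants: 21 2-[(TBS-oxy)methyl]acrylic acid; 18 7β-allyl-10β-methyl-1β-(TES-oxy)-4α-(TES-oxymethyl)-5α-decalin-6α,8α-diol
Product: 23 7β-allyl-6α-hydroxy-10β-methyl-1β-(TES-oxy)-4α-(TES-oxymethyl)-5α-decalin-8α-yl 2-[(TBS-oxy)methyl]acrylate, via mixed anhydride 22 (not isolated)
Conditions: 21, 2,4,6-trichlorobenzoyl chloride, Et3N, toluene, rt; then 18, 4-(dimethylamino)pyridine, toluene, rt
Reagents that add atoms: none
Why: Yamaguchi esterification should acylate the less hindered equatorial 8α-hydroxyl, because the 6α-hydroxyl is shielded by the ring fusion and the peri C15 silyloxymethyl group.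

Step 15
Reactants: 23 the 8α-ester with free 6α-hydroxyl
Product: 24 7β-allyl-10β-methyl-1β,6α-bis(TES-oxy)-4α-(TES-oxymethyl)-5α-decalin-8α-yl 2-[(TBS-oxy)methyl]acrylate
Conditions: Et3SiOTf, 2,6-lutidine, CH2Cl2, −78 to 0 °C
Reagents that add atoms: triethylsilyl trifluoromethanesulfonate (CC[Si](CC)(CC)OS(=O)(=O)C(F)(F)F)
Why: A silyl triflate with a hindered base silylates even the crowded 6α-hydroxyl without touching esters or alkenes.

Step 16
Reactants: 24 the fully silylated 8α-ester
Product: 26 aldehyde (24 with 7β-(2-oxoethyl) in place of allyl), via ozonide 25 (not isolated)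
Conditions: O3, CH2Cl2, −78 °C, Sudan Red 7B end-point; PPh3, −78 °C to rt
Reagents that add atoms: ozone ([O-][O+]=O)
Why: Ozonolysis with reductive work-up; the monosubstituted allyl alkene is far more electron-rich than the conjugated 1,1-disubstituted acrylate and should be cleaved selectively at the dye end-point.

Step 17
Reactants: 26 the C12 aldehyde
Product: 28 enal (24 with 7β-(3-oxoprop-1-en-2-yl) in place of allyl), via Mannich base 27 (not isolated)
Conditions: N,N-dimethylmethyleneiminium iodide, Et3N, CH2Cl2, rt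
Reagents that add atoms: N,N-dimethylmethyleneiminium iodide (C=[N+](C)C.[I-])
Why: Mannich reaction of the aldehyde with Eschenmoser's salt followed by amine elimination (α-methylenation of an aldehyde) installs C13 as the exocyclic methylene.

Step 18
Reactants: 28 the enal
Product: 29 2-[8α-acyloxy-1β,6α-bis(TES-oxy)-4α-(TES-oxymethyl)-10β-methyl-5α-decalin-7β-yl]acrylic acid (acyl = 2-[(TBS-oxy)methyl]acryloyl)
Conditions: NaClO2, NaH2PO4, 2-methyl-2-butene, t-BuOH–H2O, 0 °C to rt
Reagents that add atoms: sodium chlorite ([Na+].[O-]Cl=O)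
Why: Pinnick oxidation converts the enal into the acrylic acid under buffered conditions that leave alkenes, the ester and the hindered silyl ethers untouched.

Step 19
Reactants: 29 the acrylic acid
Product: 30 the 15-alcohol (29 with 4α-hydroxymethyl)
Conditions: pyridinium p-toluenesulfonate (cat.), MeOH–CH2Cl2, 0 °C
Reagents that add atoms: none
Why: Acid-catalysed methanolysis should remove the unhindered primary TES ether much faster than the hindered secondary TES ethers at C1 and C6 or the TBS ether.

Step 20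
Reactants: 30 the 15-alcohol
Product: 31 the 15-aldehyde (4α-formyl)
Conditions: Dess–Martin periodinane (1,1,1-triacetoxy-1,1-dihydro-1,2-benziodoxol-3(1H)-one), CH2Cl2, 0 °C to rt
Reagents that add atoms: none
Why: Dess–Martin oxidation of the primary alcohol stops at the aldehyde; the equatorial 4α-formyl group is the thermodynamic epimer, so C4 is not at risk.

Step 21
Reactants: 31 the 15-aldehyde
Product: 32 1β,6α-dihydroxy-8α-{[2-(hydroxymethyl)acryloyl]oxy}-15-oxo-4βH,5αH,7αH-eudesm-11(13)-en-12-oic acid (CNP0599450.1)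
Conditions: HF·pyridine, pyridine, THF, 0 °C to rt
Reagents that add atoms: none
Why: Buffered fluoride cleavage of the two secondary TES ethers and the primary TBS ether should spare the acrylate ester, the aldehyde and the hydroxy acid, since closure to the trans-fused lactone needs stronger acid.

**Compound list**

1 | methyl hex-5-enoate | C=CCCCC(=O)OC | starting material
2 | 1-methoxy-1-(trimethylsilyloxy)hexa-1,5-diene (E/Z mixture) | C=CCCC=C(OC)O[Si](C)(C)C | intermediate
3 | methyl 2-bromohex-5-enoate (racemic) | C=CCCC(Br)C(=O)OC | intermediate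
4 | 4,6-dimethyl-2H-pyran-2-one | CC1=CC(C)=CC(=O)O1 | starting material
5 | sodium (2Z,4Z)-6-methoxy-4-methyl-6-oxohexa-2,4-dien-2-olate | COC(=O)/C=C(C)\C=C(\C)[O-].[Na+] | intermediate
6 | dimethyl (2E)-4-acetyl-5-(but-3-en-1-yl)-3-methylhex-2-enedioate (four stereoisomers; drawn 4S,5R) | COC(=O)/C=C(\C)[C@@H](C(C)=O)[C@H](C(=O)OC)CCC=C | intermediate
7 | 1,2,4-trioxolane (ozonide) of 6 | COC(=O)/C=C(\C)[C@@H](C(C)=O)[C@H](C(=O)OC)CCC1OCOO1 | intermediate
8 | dimethyl (2E)-4-acetyl-3-methyl-5-(3-oxopropyl)hex-2-enedioate (four stereoisomers; drawn 4S,5R) | COC(=O)/C=C(\C)[C@@H](C(C)=O)[C@H](C(=O)OC)CCC=O | intermediate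
9 | methyl (3R)-2-acetyl-3-(2-methoxy-2-oxoethyl)-3-methyl-4-oxocyclohexane-1-carboxylate (C1/C2 epimers; drawn 1R,2S,3R) | COC(=O)C[C@]1(C)[C@@H](C(C)=O)[C@H](C(=O)OC)CCC1=O | intermediate
10 | methyl 10β-methyl-1,6,8-trioxo-5α-decalin-4α-carboxylate (enol form) | OC1=CC(=O)[C@H]2[C@H](C(=O)OC)CCC(=O)[C@]2(C)C1 | intermediate
11 | methyl 7-allyl-10β-methyl-1,6,8-trioxo-5α-decalin-4α-carboxylate (enol form) | OC1=C(CC=C)C(=O)[C@H]2[C@H](C(=O)OC)CCC(=O)[C@]2(C)C1 | intermediate
12 | methyl 7-allyl-8-methoxy-10β-methyl-1,6-dioxo-5α-decal-7-ene-4α-carboxylate | COC1=C(CC=C)C(=O)[C@H]2[C@H](C(=O)OC)CCC(=O)[C@]2(C)C1 | intermediate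
13 | 7-allyl-4α-(hydroxymethyl)-8-methoxy-10β-methyl-5α-decal-7-ene-1β,6β-diol | COC1=C(CC=C)[C@@H](O)[C@H]2[C@H](CO)CC[C@@H](O)[C@]2(C)C1 | intermediate
14 | 7-allyl-1β-hydroxy-4α-(hydroxymethyl)-10β-methyl-5α-decal-6-en-8-one | O=C1C[C@]2(C)[C@@H](C=C1CC=C)[C@H](CO)CC[C@H]2O | intermediate
15 | 7-allyl-10β-methyl-1β-(TES-oxy)-4α-(TES-oxymethyl)-5α-decal-6-en-8-one | O=C1C[C@]2(C)[C@@H](C=C1CC=C)[C@H](CO[Si](CC)(CC)CC)CC[C@H]2O[Si](CC)(CC)CC | intermediate
16 | 7β-allyl-6α,7α-epoxy-10β-methyl-1β-(TES-oxy)-4α-(TES-oxymethyl)-5α-decalin-8-one | O=C1C[C@]2(C)[C@@H]([C@H]3O[C@@]13CC=C)[C@H](CO[Si](CC)(CC)CC)CC[C@H]2O[Si](CC)(CC)CC | intermediate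
17 | 7β-allyl-6α-hydroxy-10β-methyl-1β-(TES-oxy)-4α-(TES-oxymethyl)-5α-decalin-8-one | O=C1C[C@]2(C)[C@@H]([C@@H](O)[C@@H]1CC=C)[C@H](CO[Si](CC)(CC)CC)CC[C@H]2O[Si](CC)(CC)CC | intermediate
18 | 7β-allyl-10β-methyl-1β-(TES-oxy)-4α-(TES-oxymethyl)-5α-decalin-6α,8α-diol | O[C@H]1C[C@]2(C)[C@@H]([C@@H](O)[C@@H]1CC=C)[C@H](CO[Si](CC)(CC)CC)CC[C@H]2O[Si](CC)(CC)CC | intermediate
19 | methyl 2-(hydroxymethyl)acrylate | C=C(CO)C(=O)OC | starting material
20 | methyl 2-[(TBS-oxy)methyl]acrylate | C=C(CO[Si](C)(C)C(C)(C)C)C(=O)OC | intermediate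
21 | 2-[(TBS-oxy)methyl]acrylic acid | C=C(CO[Si](C)(C)C(C)(C)C)C(=O)O | intermediate
22 | 2-[(TBS-oxy)methyl]acrylic 2,4,6-trichlorobenzoic anhydride | C=C(CO[Si](C)(C)C(C)(C)C)C(=O)OC(=O)c1c(Cl)cc(Cl)cc1Cl | intermediate
23 | 7β-allyl-6α-hydroxy-10β-methyl-1β-(TES-oxy)-4α-(TES-oxymethyl)-5α-decalin-8α-yl 2-[(TBS-oxy)methyl]acrylate | C=C(CO[Si](C)(C)C(C)(C)C)C(=O)O[C@H]1C[C@]2(C)[C@@H]([C@@H](O)[C@@H]1CC=C)[C@H](CO[Si](CC)(CC)CC)CC[C@H]2O[Si](CC)(CC)CC | intermediate
24 | 7β-allyl-10β-methyl-1β,6α-bis(TES-oxy)-4α-(TES-oxymethyl)-5α-decalin-8α-yl 2-[(TBS-oxy)methyl]acrylate | C=C(CO[Si](C)(C)C(C)(C)C)C(=O)O[C@H]1C[C@]2(C)[C@@H]([C@@H](O[Si](CC)(CC)CC)[C@@H]1CC=C)[C@H](CO[Si](CC)(CC)CC)CC[C@H]2O[Si](CC)(CC)CC | intermediate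
25 | ozonide of 24 (1,2,4-trioxolane at the former allyl alkene) | C=C(CO[Si](C)(C)C(C)(C)C)C(=O)O[C@H]1C[C@]2(C)[C@@H]([C@@H](O[Si](CC)(CC)CC)[C@@H]1CC3OCOO3)[C@H](CO[Si](CC)(CC)CC)CC[C@H]2O[Si](CC)(CC)CC | intermediate
26 | 24 with 7β-(2-oxoethyl) in place of allyl | C=C(CO[Si](C)(C)C(C)(C)C)C(=O)O[C@H]1C[C@]2(C)[C@@H]([C@@H](O[Si](CC)(CC)CC)[C@@H]1CC=O)[C@H](CO[Si](CC)(CC)CC)CC[C@H]2O[Si](CC)(CC)CC | intermediate
27 | 26 with a (dimethylamino)methyl group on C11 (Mannich base; C11 epimers) | C=C(CO[Si](C)(C)C(C)(C)C)C(=O)O[C@H]1C[C@]2(C)[C@@H]([C@@H](O[Si](CC)(CC)CC)[C@@H]1C(CN(C)C)C=O)[C@H](CO[Si](CC)(CC)CC)CC[C@H]2O[Si](CC)(CC)CC | intermediate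
28 | 24 with 7β-(3-oxoprop-1-en-2-yl) in place of allyl | C=C(CO[Si](C)(C)C(C)(C)C)C(=O)O[C@H]1C[C@]2(C)[C@@H]([C@@H](O[Si](CC)(CC)CC)[C@@H]1C(=C)C=O)[C@H](CO[Si](CC)(CC)CC)CC[C@H]2O[Si](CC)(CC)CC | intermediate
29 | 2-[8α-({2-[(TBS-oxy)methyl]acryloyl}oxy)-1β,6α-bis(TES-oxy)-4α-(TES-oxymethyl)-10β-methyl-5α-decalin-7β-yl]acrylic acid | C=C(CO[Si](C)(C)C(C)(C)C)C(=O)O[C@H]1C[C@]2(C)[C@@H]([C@@H](O[Si](CC)(CC)CC)[C@@H]1C(=C)C(=O)O)[C@H](CO[Si](CC)(CC)CC)CC[C@H]2O[Si](CC)(CC)CC | intermediate
30 | 29 with free 4α-hydroxymethyl | C=C(CO[Si](C)(C)C(C)(C)C)C(=O)O[C@H]1C[C@]2(C)[C@@H]([C@@H](O[Si](CC)(CC)CC)[C@@H]1C(=C)C(=O)O)[C@H](CO)CC[C@H]2O[Si](CC)(CC)CC | intermediate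
31 | 30 oxidised to the 4α-formyl compound | C=C(CO[Si](C)(C)C(C)(C)C)C(=O)O[C@H]1C[C@]2(C)[C@@H]([C@@H](O[Si](CC)(CC)CC)[C@@H]1C(=C)C(=O)O)[C@H](C=O)CC[C@H]2O[Si](CC)(CC)CC | intermediate
32 | 1β,6α-dihydroxy-8α-{[2-(hydroxymethyl)acryloyl]oxy}-15-oxo-4βH,5αH,7αH-eudesm-11(13)-en-12-oic acid | C=C(CO)C(=O)O[C@H]1C[C@]2(C)[C@@H]([C@@H](O)[C@@H]1C(=C)C(=O)O)[C@H](C=O)CC[C@H]2O | target

**Summary**

Total step count: 21. Longest linear sequence: 19 steps (steps 1–11 and 14–21, from 1).

Steps most likely to fail:

Step 4. Conjugate addition of the Breslow intermediate to the hindered, weakly electrophilic β,β-disubstituted enoate may be too slow for six-membered ring closure, so that benzoin-type addition to the C6 ketone, aldol condensation through C5–H or the aldehyde α-position, or eroded facial selectivity take over. Fallback, from 8 back to 10: the aldehyde is oxidised (NaClO2, NaH2PO4, 2-methyl-2-butene) to the carboxylic acid F1 and converted with diphenyl diselenide and PBu3 into the Se-phenyl selenoester F2. Slow addition of Bu3SnH with azobisisobutyronitrile in benzene at 80 °C generates the acyl radical, which should close ring A by 6-exo-trig addition to C10 and give 9 together with its C10 epimers F3. The mixture is taken through step 5 to the racemic trione, and 10 is separated from the enantiomeric trione F4 by preparative chromatography on a chiral stationary phase before rejoining the route at step 6.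

Step 5. Ring closure may run under kinetic control and deliver the cis ring fusion, because once the dione enolate has formed C5–H no longer exchanges under methoxide. Fallback, from 9 back to 12: the cis-fused trione F5 is accepted, allylated to the allyl trione F6 and O-methylated to the enol ether F7 under the conditions of steps 6 and 7. F7 is then epimerised with NaOMe in MeOH, where C5–H is α′ to the vinylogous ester carbonyl and no longer shielded by a neighbouring enolate; reprotonation from the axial α face, anti to the C10 methyl, should give the trans-fused 12.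

Step 14. Acylation may fail to discriminate O8 from O6, or over-acylate. Fallback, from 16 back to 24: the two oxygens are introduced one after the other. The epoxy ketone is opened with SmI2 (THF–MeOH, −78 °C) and the hydroxy ketone 17 is isolated; O6 is silylated (Et3SiOTf, 2,6-lutidine) to the silyl ether ketone F8; the C8 ketone is reduced (Li, NH3, t-BuOH) to the alcohol F9, in which only O8 is free; Yamaguchi esterification with 21 then gives 24.

Further compounds
F1 | step 4 | (5E)-4-(methoxycarbonyl)-5-acetyl-7-methoxy-6-methyl-7-oxohept-5-enoic acid type acid from 8 (CHO oxidised to CO2H) | COC(=O)/C=C(\C)[C@@H](C(C)=O)[C@H](C(=O)OC)CCC(=O)O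
F2 | step 4 | Se-phenyl selenoester of F1 | COC(=O)/C=C(\C)[C@@H](C(C)=O)[C@H](C(=O)OC)CCC(=O)[Se]c1ccccc1
F3 | step 4 | (3S)-epimers of 9 (C10 epimer; drawn 1R,2S,3S) | COC(=O)C[C@@]1(C)[C@@H](C(C)=O)[C@H](C(=O)OC)CCC1=O
F4 | step 4 | enantiomer of 10 | OC1=CC(=O)[C@@H]2[C@@H](C(=O)OC)CCC(=O)[C@@]2(C)C1
F5 | step 5 | methyl 10β-methyl-1,6,8-trioxo-5β-decalin-4α-carboxylate (cis-fused; enol form) | OC1=CC(=O)[C@@H]2[C@H](C(=O)OC)CCC(=O)[C@]2(C)C1
F6 | step 5 | methyl 7-allyl-10β-methyl-1,6,8-trioxo-5β-decalin-4α-carboxylate (enol form) | OC1=C(CC=C)C(=O)[C@@H]2[C@H](C(=O)OC)CCC(=O)[C@]2(C)C1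
F7 | step 5 | methyl 7-allyl-8-methoxy-10β-methyl-1,6-dioxo-5β-decal-7-ene-4α-carboxylate | COC1=C(CC=C)C(=O)[C@@H]2[C@H](C(=O)OC)CCC(=O)[C@]2(C)C1
F8 | step 14 | 7β-allyl-10β-methyl-1β,6α-bis(TES-oxy)-4α-(TES-oxymethyl)-5α-decalin-8-one | O=C1C[C@]2(C)[C@@H]([C@@H](O[Si](CC)(CC)CC)[C@@H]1CC=C)[C@H](CO[Si](CC)(CC)CC)CC[C@H]2O[Si](CC)(CC)CC
F9 | step 14 | 7β-allyl-10β-methyl-1β,6α-bis(TES-oxy)-4α-(TES-oxymethyl)-5α-decalin-8α-ol | O[C@H]1C[C@]2(C)[C@@H]([C@@H](O[Si](CC)(CC)CC)[C@@H]1CC=C)[C@H](CO[Si](CC)(CC)CC)CC[C@H]2O[Si](CC)(CC)CC
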